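**Plan**
- The retrosynthesis first cuts both C2–Br bonds at once. Each C2(Br)=C3 unit of a pyrrole ring is read as the enol bromide of a lactam, which leads to 6,6'-dibromo-3,3'-bioxindole. It then cuts the central C3–C3' bond to give two molecules of 6-bromooxindole.
- Enabling feature: the target is a twofold-symmetric dimer joined at the two pyrrole-ring C3 atoms, and each C3 is flanked by a C2 that can carry oxygen. At that oxidation level C3 is the nucleophilic carbon of an electron-rich 2-siloxyindole, and one silicon atom can bridge the two C2 oxygens.
- Forward order: all four rings are bought intact in 6-bromooxindole. The sequence is N-Boc protection, O–Si–O tethering of two halves, anodic C3–C3' coupling through a temporary seven-membered ring that loses silicon in the same flask, Boc removal, and a two-directional POBr3 deoxybromination that aromatises both pyrrole rings.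
- The C6 bromines come with the starting material and never meet a transition metal or an organometallic reagent. The C2 bromines replace the helper oxygens in the last step.
- Stereochemistry: the target has no stereocentre. C3 and C3' of the bioxindoles are transient centres, formed as a rac/meso mixture and erased on aromatisation.

Key step: step 3

Assumption: the target SMILES carries no descriptor for the C3–C3' axis, so the biaryl axis is treated as configurationally unassigned and nothing stereochemical has to be controlled.

Step 1
Reactants: 1 6-bromoindolin-2-one (6-bromooxindole)
Product: 2 tert-butyl 6-bromo-2-oxoindoline-1-carboxylate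
Conditions: Boc2O (1.2 equiv), Na2CO3, THF, 60 °C
Reagents that add atoms: di-tert-butyl dicarbonate, CC(C)(C)OC(=O)OC(=O)OC(C)(C)C
Why: N-acylation of the lactam N–H with Boc2O under a weak carbonate base is the standard N-Boc protection of oxindoles; without DMAP or a strong base the C3 enolate is not formed, so O- and C-acylation stay out, and the Boc group blocks N1 and acidifies C3–H for step 2.

Step 2
Reactants: 2 tert-butyl 6-bromo-2-oxoindoline-1-carboxylate (2 equiv)
Product: 3 di-tert-butyl 2,2'-[(diisopropylsilanediyl)bis(oxy)]bis(6-bromo-1H-indole-1-carboxylate)
Conditions: iPr2Si(OTf)2 (0.5 equiv per 2), Et3N, CH2Cl2, 0 °C to rt, Ar; quick filtration through Et3N-deactivated silica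
Reagents that add atoms: diisopropylsilyl bis(trifluoromethanesulfonate), CC(C)[Si](OS(=O)(=O)C(F)(F)F)(OS(=O)(=O)C(F)(F)F)C(C)C
Why: Soft enolisation and O-silylation of N-Boc-oxindoles with a silyl triflate and Et3N is the standard entry to N-Boc-2-siloxyindoles, it is driven by aromatisation of the pyrrole ring, and half an equivalent of the difunctional silyl bis-triflate should give the symmetric silyl bis-enol ether as it does in the ketone series.

Step 3
Reactants: 3 di-tert-butyl 2,2'-[(diisopropylsilanediyl)bis(oxy)]bis(6-bromo-1H-indole-1-carboxylate)
Product: 5 di-tert-butyl 6,6'-dibromo-2,2'-dioxo-[3,3'-biindoline]-1,1'-dicarboxylate (rac/meso mixture), via ring-closed dioxasilepine dication 4 (not isolated)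
Conditions: undivided cell, reticulated vitreous carbon anode, Pt cathode, constant current (2.1 F/mol), Et4NOTs (0.1 M), 2,6-lutidine, MeOH/CH2Cl2 (1:4), 0 °C, Ar
Reagents that add atoms: none
Why: Proposed new method: the N-Boc-2-siloxyindole is by far the most easily oxidised group in 3, so the anode takes one electron from one pyrrole-ring enol ether, the tethered partner attacks the resulting radical cation C3' to C3, a second electron is removed to give dication 4, and methanol strips the silicon from both oxygens to unveil the two lactams while the cathode turns the released protons into H2. The closest known reaction types are the oxidative coupling of dialkylsilyl bis-enol ethers of ketones to 1,4-diketones by (NH4)2Ce(NO3)6 and the anodic cyclisation of silyl enol ethers in MeOH/2,6-lutidine electrolytes; neither has been shown on lactam-derived 2-siloxyindoles or for a C3–C3' bond between two oxindoles. The only ring closed is the temporary seven-membered 1,3,2-dioxasilepine (Si, O, C2, C3, C3', C2', O), formed in a 7-endo-trig mode in which both enol C=C bonds lie inside the new ring, and it is opened again in the same flask. C3 and C3' become stereocentres whose relative configuration is set only by the conformation of that ring, and either the rac or the meso product serves because both centres become sp2 in step 5. The step needs C3–C3' coupling in preference to C–N, C–O or solvent capture and a stop at the two-electron level: Boc blocks and deactivates N1, the tether holds C3 and C3' within bonding distance, and loss of silicon turns each half into an N-acyl lactam that is far harder to oxidise than 3, while the C6–Br bonds are inert at both electrodes. If a Si–O bond breaks before the C–C bond forms, the freed benzylic, carbonyl-flanked oxindol-3-yl radical has no better outlet than dimerisation at C3, which gives the same product.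

Step 4
Reactants: 5 di-tert-butyl 6,6'-dibromo-2,2'-dioxo-[3,3'-biindoline]-1,1'-dicarboxylate
Product: 6 6,6'-dibromo-[3,3'-biindoline]-2,2'-dione (6,6'-dibromo-3,3'-bioxindole, rac/meso mixture)
Conditions: TFA/CH2Cl2 (1:3), 0 °C to rt, Ar
Reagents that add atoms: none
Why: Acidolytic Boc cleavage (loss of the tert-butyl cation, then decarboxylation) is fast for imide-type N-Boc lactams, leaves the aryl bromides and the C3–C3' bond untouched, and the acidic medium keeps the C3–H positions from enolising and being oxidised by air.

Step 5
Reactants: 6 6,6'-dibromo-[3,3'-biindoline]-2,2'-dione
Product: 7 2,2',6,6'-tetrabromo-1H,1'H-3,3'-biindole (target)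
Conditions: POBr3 (5 equiv), imidazole (2.5 equiv), ClCH2CH2Cl, 80 °C; then cold aq. NaHCO3
Reagents that add atoms: phosphorus oxybromide, O=P(Br)(Br)Br
Why: Two-directional deoxybromination of a lactam with POBr3 (Vilsmeier-type O-phosphorylation, bromide displacement at C2, loss of the C3 proton) is the known conversion of oxindoles into 2-bromoindoles; here it is driven by aromatisation of both pyrrole rings, erases both C3 stereocentres and puts bromine only where oxygen was.

**Compound list**
1 | 6-bromoindolin-2-one (6-bromooxindole) | O=C1Cc2ccc(Br)cc2N1 | starting material
2 | tert-butyl 6-bromo-2-oxoindoline-1-carboxylate | CC(C)(C)OC(=O)N1C(=O)Cc2ccc(Br)cc21 | intermediate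
3 | di-tert-butyl 2,2'-[(diisopropylsilanediyl)bis(oxy)]bis(6-bromo-1H-indole-1-carboxylate) | CC(C)[Si](Oc1cc2ccc(Br)cc2n1C(=O)OC(C)(C)C)(Oc1cc2ccc(Br)cc2n1C(=O)OC(C)(C)C)C(C)C | intermediate
4 | ring-closed dication: 2,2-diisopropyl-1,3,2-dioxasilepine whose C2–C3 and C2'–C3' edges belong to two N-Boc-6-bromo-3H-indolium units joined C3–C3' (no configuration defined) | CC(C)[Si]1(C(C)C)OC2=[N+](C(=O)OC(C)(C)C)c3cc(Br)ccc3C2C2c3ccc(Br)cc3[N+](C(=O)OC(C)(C)C)=C2O1 | intermediate
5 | di-tert-butyl 6,6'-dibromo-2,2'-dioxo-[3,3'-biindoline]-1,1'-dicarboxylate (rac/meso mixture, no configuration defined) | CC(C)(C)OC(=O)N1C(=O)C(c2ccc(Br)cc21)C1C(=O)N(C(=O)OC(C)(C)C)c2cc(Br)ccc21 | intermediate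
6 | 6,6'-dibromo-[3,3'-biindoline]-2,2'-dione (rac/meso mixture, no configuration defined) | O=C1Nc2cc(Br)ccc2C1C1C(=O)Nc2cc(Br)ccc21 | intermediate
7 | 2,2',6,6'-tetrabromo-1H,1'H-3,3'-biindole | Brc1ccc2c(-c3c(Br)[nH]c4cc(Br)ccc34)c(Br)[nH]c2c1 | target

Total step count: 5. Longest linear sequence: 5.

**Steps most likely to fail**

Step 3 (Proposed new method). Three processes threaten it. The tether may solvolyse in the methanolic electrolyte before oxidation. Methanol may capture the radical cation at C3. The ring-closed cation may lose the C3 proton instead of silicon, which would re-create an oxidisable enol ether and carry material past the two-electron level. The fallback uses known chemistry, sets out from 1 and comes back at 6, replacing steps 1 to 4. Compound 1 is condensed with purchased 6-bromoisatin F1 in AcOH with catalytic concentrated HCl at reflux (acid-catalysed aldol condensation with dehydration). This makes the same C3–C3' connection as a double bond in (E)-6,6'-dibromoisoindigo F2. Zn dust in AcOH then saturates the central alkene without touching the aryl bromides and gives 6.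

Step 5. The poorly soluble bis-lactam may be activated on one side only. An activated lactam may be captured by the neighbouring lactam oxygen, closing a ring across C2/C2'. The 2-bromoindole may also erode under acid. The fallback sets out from 6 and comes back at 7, and it installs bromine electrophilically instead of by oxygen replacement. Both lactams are reduced with BH3·THF (lactam reduction followed by dehydrative aromatisation) to 6,6'-dibromo-1H,1'H-3,3'-biindole F3. The free C2 and C2' positions, the most nucleophilic sites left on a 3-substituted indole, are then brominated with NBS (2 equiv, THF, −78 °C to 0 °C).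

Step 2. The second substitution at silicon may stay incomplete, the bis-enol ether may hydrolyse on isolation, or the silyl triflate may cleave the Boc group. The fallback sets out from 2 and comes back at 5, replacing steps 2 and 3 and giving up the tether for an intermolecular coupling. Compound 2 is O-silylated with TBSOTf/Et3N to the sturdier monomer tert-butyl 6-bromo-2-[(tert-butyldimethylsilyl)oxy]-1H-indole-1-carboxylate F4. This is homocoupled with a chemical oxidant (Cu(OTf)2/Cu2O, MeCN, 0 °C), the known oxidative dimerisation of silyl enol ethers.

**Further compounds**
F1 | step 3 | 6-bromoisatin (6-bromoindoline-2,3-dione, purchased co-reactant) | O=C1Nc2cc(Br)ccc2C1=O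
F2 | step 3 | (E)-6,6'-dibromoisoindigo | O=C1Nc2cc(Br)ccc2/C1=C1\C(=O)Nc2cc(Br)ccc21
F3 | step 5 | 6,6'-dibromo-1H,1'H-3,3'-biindole | Brc1ccc2c(-c3c[nH]c4cc(Br)ccc34)c[nH]c2c1
F4 | step 2 | tert-butyl 6-bromo-2-[(tert-butyldimethylsilyl)oxy]-1H-indole-1-carboxylate | CC(C)(C)OC(=O)n1c(O[Si](C)(C)C(C)(C)C)cc2ccc(Br)cc21
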